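All constants stand for no real mixture, and the outcome is calculated.

I would reckon the three flasks as one sum rather than guess each: find how much L reaches G and count the rest as paired off.

in all of them: G 0.46 M; time 1.5 h

| charge | L |
|---|---|
| green | 1.90 M |
| violet | 0.480 M |
| teal | 0.970 M |

    L + D ⇌ L.D, settled at all times (K1 = 1800 M⁻¹)
    2 L → L2 (k2 = 0.071 M⁻¹ s⁻¹)
    G + L → D + Z (k3 = 0.016 M⁻¹ s⁻¹)
    Z → J (k4 = 0.0015 s⁻¹)
    G + D → G.D (k5 = 0.11 M⁻¹ s⁻¹)

1. part of the G that has reacted at the end, green
2. part of the G that has reacted at the end, violet
3. part of the G that has reacted at the end, teal
4. what raising the concentration of L from its lowest to its highest value here does to the part of the G that has reacted (changes below 5 percentage points count as none) (it falls / it rises / no change)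

Free L has two exits. Pairing takes it at twice its constant times [L] squared. Each turn of G + L also takes two free L, one consumed and one caught by the new D, since K times [L] is 860 at the start of violet. So L.D is the resting state of D while L lasts. The exits balance at the crossover concentration X, the constant of G + L over that of pairing (0.225) times the mean [G]. Above X, L mostly pairs; below it, L mostly goes to G, and that includes the L later freed from L.D.

Integrating gives the reach S = X ln(1 + [L]/X), with [L] as charged. Each unit of S costs two G, one with L and one with D.

As a first guess I put mean [G] at 0.7 of its charge, so X is 0.0726 M. S is then 0.240 M for green, 0.147 M for violet and 0.193 M for teal.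

Going round once more, I take mean [G] as the charge less 0.750 of S. S becomes 0.217 M, 0.154 M and 0.191 M. Twice S over the charge of G gives 94.4% for green, 67.1% for violet and 82.9% for teal, so with more L the part reacted: it rises.

Your forecast says 81%, 67% and 76%, and it rises, holding that “its time-integrated exposure grows only logarithmically with starting concentration”. My green and teal lie above yours.

The simulation gives 91.9% for green, 66.7% for violet and 83.1% for teal: it rises, by 25 percentage points. Green stands above violet because its charge of L is larger, and with the pairing step taken away that gap shrinks from 25 points to 0.62 points. Violet's S of 0.154 M stands beside its J of 0.153 M. For one more flask, like teal but with 1.8 M of G, my X is 0.334 M, against the first guess of 0.0726 M for the charge of teal. S is then 0.455 M, which gives 50.6%, and that flask reacted 51.3%.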